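**Retrosynthetic overview**

1. Rabdosin B ⇐ C15 oxidation (SeO2, then MnO2) of 15-deoxo compound 23 ⇐ one-flask radical bicyclization of bromo-diene aldehyde 22: the C16 vinyl radical closes ring D (C13–C16), and the resulting C12 radical closes ring C by forming the C11–C12 bond on the C11 formyl group.
2. Enabling feature: quaternary C8 is both the lactone α-carbon and a bridgehead of the bicyclo[3.2.1]octane (rings C and D), so its three arms C9–C11H=O, C14–C13=C12 and C15–C16(Br)=C17 sit in 5-exo/6-exo register. The exocyclic C16=C17 on ring D is the footprint of the vinyl radical and the C11 carbinol that of the aldehyde.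
3. 22 ⇐ two enolate alkylations at C8 of spiro-δ-lactone 13 (allyl first, then 2-bromoallyl anti to the C9 substituent) ⇐ lactone ring (C7, C8, C9, C10, C20, O) by Michael addition of ring-A formyl ketone 5 to menthyloxyfuranone 6 (sets C9 and C10), then translactonization.
4. 5 ⇐ copper-catalysed asymmetric vinyl addition/formylation of 4,4-dimethylcyclohexenone (sets C5). The C1 and C6 oxygens come from the ketone and the vinyl group.
5. Ring order: A (starting material) → lactone ring → D → C, the last two in the key step.

Key step: step 12

Remark: locants C1–C20 are the ent-kaurane locants of the target (ring A = C1–C5, C10; ring C = C8, C9, C11–C14; ring D = C8, C13–C16), and both antipodes of 5-(menthyloxy)furan-2(5H)-one are assumed purchasable, the one used (6) deriving from (+)-menthol.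

**Route**

Step 1
Reactants: 1 4,4-dimethylcyclohex-2-en-1-one; 2 vinylmagnesium bromide; 3 2,2,2-trifluoroethyl formate
Product: 5 (3R)-2-(hydroxymethylidene)-4,4-dimethyl-3-vinylcyclohexan-1-one, via bromomagnesium enolate 4 (not isolated)
Conditions: CuBr·SMe2 (5 mol %), (R)-1-[(S)-2-(diphenylphosphino)ferrocenyl]ethyldicyclohexylphosphine or its antipode (6 mol %; the antipode that gives 3R is kept), t-BuOMe, −78 °C; then 3, −78 → 0 °C
Reagents that add atoms: none
Why: Copper-catalysed enantioselective conjugate addition of a Grignard reagent, in which the chiral ferrocenyl diphosphine–copper complex selects the enone face and so sets C5, followed by Claisen-type C-formylation of the regiodefined magnesium enolate by the activated formate.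

Step 2
Reactants: 5 (3R)-2-(hydroxymethylidene)-4,4-dimethyl-3-vinylcyclohexan-1-one; 6 (5S)-5-{[(1S,2R,5S)-5-methyl-2-(propan-2-yl)cyclohexyl]oxy}furan-2(5H)-one
Product: 7 Michael adduct (ring-A 2-formyl ketone carrying the 5-menthyloxy-γ-butyrolactone at quaternary C10)
Conditions: Et3N (0.3 equiv), CH2Cl2, 0 °C → rt
Reagents that add atoms: none
Why: Amine-mediated Michael addition of a 1,3-dicarbonyl donor to a butenolide: C9 is set by attack trans to the menthyloxy group of 6, and quaternary C10 by attack of the planar enolate on the face anti to the adjacent vinyl group on C5, which places C20 cis and C9 trans to that group.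

Step 3
Reactants: 7 Michael adduct
Product: 8 hydroxymethyl γ-lactone (C20 alcohol)
Conditions: NaBH4 (0.3 equiv), CH2Cl2–MeOH, −78 °C; AcOH quench at −78 °C
Reagents that add atoms: none
Why: Chemoselective borohydride reduction of the aldehyde, which at −78 °C is far more electrophilic than the ketone flanked by quaternary C10 and than the lactone; no stereocenter is formed.

Step 4
Reactants: 8 hydroxymethyl γ-lactone
Product: 9 spiro δ-lactone keto aldehyde
Conditions: ClBu2SnOSnBu2Cl (5 mol %), toluene, 60 °C
Reagents that add atoms: none
Why: Tin-catalysed intramolecular transesterification (pseudo-ester to normal ester): the C20 hydroxyl attacks C7 to close the six-membered spiro lactone and the expelled hemiacetal collapses to the C11 aldehyde and menthol, the neutral catalyst avoiding both C9 epimerisation and the acid pathway that would tie the C20 hydroxyl to C11 as a cyclic acetal.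

Step 5
Reactants: 9 spiro δ-lactone keto aldehyde
Product: 10 spiro δ-lactone keto dimethyl acetal
Conditions: MeOSiMe3 (4 equiv), TMSOTf (5 mol %), CH2Cl2, −78 °C; pyridine quench
Reagents that add atoms: methoxytrimethylsilane CO[Si](C)(C)C
Why: Silyl-triflate-catalysed acetalisation with an alkoxysilane under aprotic conditions, selective for the aldehyde over the hindered C1 ketone and leaving the lactone closed.

Step 6
Reactants: 10 spiro δ-lactone keto dimethyl acetal
Product: 12 spiro δ-lactone 1,6-diol, via keto aldehyde 11 (not isolated)
Conditions: O3, CH2Cl2–MeOH (4:1), −78 °C; then CeCl3·7H2O and NaBH4, −78 → −20 °C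
Reagents that add atoms: ozone [O-][O+]=O
Why: Ozonolysis of the only alkene with reductive work-up gives the C6 alcohol, and the cerium-assisted borohydride reduces the C1 ketone by axial hydride delivery anti to the axial C20–O substituent on C10, which sets the equatorial C1 hydroxyl cis to C20 and C6.

Step 7
Reactants: 12 spiro δ-lactone 1,6-diol
Product: 13 bis(triethylsilyl) ether
Conditions: TESCl (3 equiv), imidazole, DMAP (cat.), DMF, 0 → 40 °C
Reagents that add atoms: chlorotriethylsilane CC[Si](Cl)(CC)CC
Why: Standard silylation of both hydroxyls, so that the enolate steps that follow meet no acidic or acylable group.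

Step 8
Reactants: 13 bis(triethylsilyl) ether; 14 allyl bromide
Product: 16 8-allyl lactone, via lithium enolate 15 (not isolated)
Conditions: LiN(i-Pr)2, THF, −78 °C; then 14, DMPU, −78 → −40 °C
Reagents that add atoms: none
Why: Alkylation of the lactone lithium enolate with an allylic bromide; the allyl group should enter anti to the C9 substituent, but the C8 configuration is inconsequential because C8 is enolised again in step 9.

Step 9
Reactants: 16 8-allyl lactone; 17 2,3-dibromopropene
Product: 19 8-allyl-8-(2-bromoprop-2-enyl) lactone, via lithium enolate 18 (not isolated)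
Conditions: LiN(i-Pr)2, THF, −78 °C; then 17, DMPU, −78 → −30 °C
Reagents that add atoms: none
Why: Second enolate alkylation (SN2 at the allylic bromide of 17, the vinylic bromide being inert): the electrophile should enter anti to the dimethoxymethyl group on C9, which fixes quaternary C8 with the bromoallyl arm trans and the allyl arm cis to C11.

Step 10
Reactants: 19 8-allyl-8-(2-bromoprop-2-enyl) lactone
Product: 21 1,6-diacetate dimethyl acetal, via diol 20 (not isolated)
Conditions: Bu4NF, AcOH (1:1), THF, 0 °C → rt; then Ac2O, pyridine, DMAP (cat.), rt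
Reagents that add atoms: acetic anhydride CC(=O)OC(C)=O
Why: Buffered fluoride desilylation followed in the same flask by DMAP-catalysed acetylation installs the two acetates of the target before the C11 hydroxyl exists.

Step 11
Reactants: 21 1,6-diacetate dimethyl acetal
Product: 22 1,6-diacetate aldehyde (bromo-diene aldehyde)
Conditions: TESOTf, 2,4,6-collidine, CH2Cl2, 0 °C; then H2O
Reagents that add atoms: water O
Why: Silyl triflate–collidine cleavage of the dimethyl acetal through a pyridinium intermediate and its hydrolysis, a non-protic unmasking that spares the acetates and avoids participation of the lactone carbonyl.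

Step 12
Reactants: 22 1,6-diacetate aldehyde (bromo-diene aldehyde)
Product: 23 15-deoxorabdosin B
Conditions: Bu3SnH (1.3 equiv) and AIBN (0.2 equiv) added by syringe pump over 8 h, PhH (0.003 M), 80 °C
Reagents that add atoms: none
Why: Bu3Sn• abstracts bromine from C16, the C16 vinyl radical attacks C13 of the allyl arm, the primary C12 radical so formed attacks the carbon of the C11 formyl group (making the C11–C12 bond), and the alkoxyl radical is reduced by Bu3SnH, which carries the chain. The closest known reaction types are the 5-exo cyclization of 2-bromoallyl-derived vinyl radicals to methylenecyclopentanes and bicyclo[3.2.1]octanes and the 6-exo cyclization of alkyl radicals onto aldehydes to cyclohexanols, here run in tandem. Ring D closes by 5-exo-trig attack on the alkene and ring C by 6-exo-trig attack on the C=O group. C13 is set in the first closure, where the chair-like transition state keeps the bulky C9 branch of the lactone on quaternary C8 pseudo-equatorial and the flat C7 carbonyl pseudo-axial so that the CH2• arm ends cis to C9 (the only isomer able to reach the aldehyde), and C11 is set in the second, where the radical approaches anti to the C9–C10 bond (the spiro carbon cannot sit 1,3-diaxial to C14, so ring C should close through a boat-like array) with the formyl oxygen turned outward, giving the hydroxyl cis to H9 and trans to C10 as in the target. The step needs 5-exo rather than 6-endo closure and closure faster than 1,5-hydrogen transfer from the formyl group to the vinyl radical, secured by the high rate of vinyl radical addition to a terminal alkene held on the same quaternary carbon, and it needs carbonyl addition of the C12 radical faster than hydrogen transfer from the stannane or homoallyl rearrangement, secured by slow addition of Bu3SnH at high dilution and by the cis arrangement of radical and formyl group on the new ring D.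

Step 13
Reactants: 23 15-deoxorabdosin B
Product: 24 15-hydroxy-15-deoxorabdosin B
Conditions: SeO2 (0.5 equiv), t-BuOOH (3 equiv), CH2Cl2, 0 °C → rt
Reagents that add atoms: tert-butyl hydroperoxide CC(C)(C)OO
Why: Selenium dioxide allylic oxidation (ene reaction, then [2,3]-shift) at C15, the only allylic methylene since the other allylic position is the bridgehead C13; the configuration of the new carbinol is irrelevant because it is oxidised in step 14.

Step 14
Reactants: 24 15-hydroxy-15-deoxorabdosin B
Product: 25 Rabdosin B
Conditions: MnO2 (excess), CH2Cl2, rt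
Reagents that add atoms: none
Why: Manganese dioxide oxidises only the allylic C15 alcohol, leaving the non-allylic C11 hydroxyl, and completes the α-methylene ketone.

**Compound list**

1 | 4,4-dimethylcyclohex-2-en-1-one | CC1(C)C=CC(=O)CC1 | starting material
2 | vinylmagnesium bromide | C=C[Mg]Br | starting material
3 | 2,2,2-trifluoroethyl formate | O=COCC(F)(F)F | starting material
4 | bromomagnesium enolate of (3R)-4,4-dimethyl-3-vinylcyclohexanone (enolate toward the vinyl-bearing carbon) | Br[Mg]OC1=C[C@H](C=C)C(C)(C)CC1 | intermediate
5 | (3R,Z)-2-(hydroxymethylidene)-4,4-dimethyl-3-vinylcyclohexan-1-one (enol form of the 2-formyl ketone) | O/C=C1\C(=O)CCC(C)(C)[C@H]1C=C | intermediate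
6 | (5S)-5-{[(1S,2R,5S)-5-methyl-2-(propan-2-yl)cyclohexyl]oxy}furan-2(5H)-one | O=C1C=C[C@@H](O[C@H]2C[C@@H](C)CC[C@@H]2C(C)C)O1 | starting material
7 | Michael adduct: ring-A ketone whose quaternary C10 bears a formyl group (C20, cis to the C5 vinyl group) and C9; C9 is C4 of a 5-menthyloxy-γ-butyrolactone (C7 carbonyl), with C10 and the menthyloxy group trans on that ring | O=C1CCC(C)(C)[C@@H](C=C)[C@]1(C=O)[C@H]2CC(=O)O[C@@H]2O[C@H]3C[C@@H](C)CC[C@@H]3C(C)C | intermediate
8 | as 7 with the C20 formyl group reduced to CH2OH | O=C1CCC(C)(C)[C@@H](C=C)[C@]1(CO)[C@H]2CC(=O)O[C@@H]2O[C@H]3C[C@@H](C)CC[C@@H]3C(C)C | intermediate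
9 | spiro δ-lactone keto aldehyde: ring A (C1 ketone, C5 vinyl) spiro at C10 to the lactone C20H2–O–C7(=O)–C8H2–C9H(CHO); C20 cis to the vinyl group on ring A | O=C1CCC(C)(C)[C@@H](C=C)[C@@]12COC(=O)C[C@H]2C=O | intermediate
10 | dimethyl acetal of 9 at C11 | O=C1CCC(C)(C)[C@@H](C=C)[C@@]12COC(=O)C[C@H]2C(OC)OC | intermediate
11 | C6 aldehyde from ozonolysis of the vinyl group of 10 | O=C1CCC(C)(C)[C@@H](C=O)[C@@]12COC(=O)C[C@H]2C(OC)OC | intermediate
12 | 1,6-diol: C1 hydroxyl cis to C20 and to the C5 hydroxymethyl group | O[C@H]1CCC(C)(C)[C@@H](CO)[C@@]12COC(=O)C[C@H]2C(OC)OC | intermediate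
13 | bis(triethylsilyl) ether of 12 | CC[Si](CC)(CC)O[C@H]1CCC(C)(C)[C@@H](CO[Si](CC)(CC)CC)[C@@]12COC(=O)C[C@H]2C(OC)OC | intermediate
14 | allyl bromide | C=CCBr | starting material
15 | lithium enolate of 13 (C7–C8) | CC[Si](CC)(CC)O[C@H]1CCC(C)(C)[C@@H](CO[Si](CC)(CC)CC)[C@@]12COC(O[Li])=C[C@H]2C(OC)OC | intermediate
16 | 8-allyl derivative of 13 (allyl trans to the C9 dimethoxymethyl group; the C8 epimer serves equally) | CC[Si](CC)(CC)O[C@H]1CCC(C)(C)[C@@H](CO[Si](CC)(CC)CC)[C@@]12COC(=O)[C@H](CC=C)[C@H]2C(OC)OC | intermediate
17 | 2,3-dibromopropene | C=C(Br)CBr | starting material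
18 | lithium enolate of 16 | CC[Si](CC)(CC)O[C@H]1CCC(C)(C)[C@@H](CO[Si](CC)(CC)CC)[C@@]12COC(O[Li])=C(CC=C)[C@H]2C(OC)OC | intermediate
19 | 8-allyl-8-(2-bromoprop-2-enyl) lactone (allyl cis, bromoallyl trans to the C9 dimethoxymethyl group) | CC[Si](CC)(CC)O[C@H]1CCC(C)(C)[C@@H](CO[Si](CC)(CC)CC)[C@@]12COC(=O)[C@](CC=C)(CC(Br)=C)[C@H]2C(OC)OC | intermediate
20 | 1,6-diol from 19 | O[C@H]1CCC(C)(C)[C@@H](CO)[C@@]12COC(=O)[C@](CC=C)(CC(Br)=C)[C@H]2C(OC)OC | intermediate
21 | 1,6-diacetate of 20 | CC(=O)O[C@H]1CCC(C)(C)[C@@H](COC(C)=O)[C@@]12COC(=O)[C@](CC=C)(CC(Br)=C)[C@H]2C(OC)OC | intermediate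
22 | aldehyde from 21 (C9 formyl; cyclization substrate) | CC(=O)O[C@H]1CCC(C)(C)[C@@H](COC(C)=O)[C@@]12COC(=O)[C@](CC=C)(CC(Br)=C)[C@H]2C=O | intermediate
23 | 15-deoxorabdosin B (C15 is CH2; all other centres as in the target) | C=C1C[C@]23C[C@H]1C[C@H](O)[C@H]2[C@]1(COC3=O)[C@@H](OC(C)=O)CCC(C)(C)[C@H]1COC(C)=O | intermediate
24 | 15-hydroxy-15-deoxorabdosin B (C15 carbinol configuration not controlled and not needed) | C=C1C(O)[C@]23C[C@H]1C[C@H](O)[C@H]2[C@]1(COC3=O)[C@@H](OC(C)=O)CCC(C)(C)[C@H]1COC(C)=O | intermediate
25 | Rabdosin B | C=C1C(=O)[C@]23C[C@H]1C[C@H](O)[C@H]2[C@]1(COC3=O)[C@@H](OC(C)=O)CCC(C)(C)[C@H]1COC(C)=O | target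

**Summary**

Total step count: 14. Longest linear sequence: 14 steps (from 1).

Steps most likely to fail:

Step 12. The C12 radical may add to the formyl group with poor facial selectivity (the alkoxyl radical forms reversibly, so the C11 ratio can drift), and part of it may be lost by hydrogen transfer from the stannane. The fallback takes the C11 configuration out of the radical event. Setting out from 22, the cyclization is run as described and the mixture of 23 and its C11 epimer F1 is oxidised with DMP (1,1,1-triacetoxy-1,1-dihydro-1,2-benziodoxol-3(1H)-one) to the single 11-ketone F2. F2 is then reduced with LiBH(s-Bu)3 at −78 °C; hydride should enter from the face of ring C opposite the C15–C16 bridge, as is usual for bicyclo[3.2.1]octan-3-ones, and this returns to 23.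

Step 2. The congested adduct (quaternary C10 next to tertiary C9) may revert by retro-Michael reaction or form sluggishly under the equilibrating amine conditions. The fallback is an irreversible Mukaiyama–Michael addition. Setting out from 5, silylation (TBSOTf, Et3N) gives the silyl enol ether F3, which should add to 6 under TBSOTf catalysis at −78 °C to give the silyl ketene acetal F4; aqueous acidic work-up returns to 7.

Step 1. Enantioselectivity may erode through uncatalysed or poorly ligand-controlled addition of the vinyl Grignard reagent. The fallback replaces catalyst control by resolution through the auxiliary. Setting out from 1, the addition/formylation is run with CuI alone to give 5 together with its enantiomer F5. The racemate is taken through step 2 with enantiopure 6, and the diastereomeric adduct F6 that arises from F5 is removed by chromatography or crystallisation, returning to 7.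

Further compounds
F1 | step 12 | C11 epimer of 23 (11-hydroxyl trans to H9) | C=C1C[C@]23C[C@H]1C[C@@H](O)[C@H]2[C@]1(COC3=O)[C@@H](OC(C)=O)CCC(C)(C)[C@H]1COC(C)=O
F2 | step 12 | 11-ketone corresponding to 23 | C=C1C[C@]23C[C@H]1CC(=O)[C@H]2[C@]1(COC3=O)[C@@H](OC(C)=O)CCC(C)(C)[C@H]1COC(C)=O
F3 | step 2 | (3R)-2-[(tert-butyldimethylsilyloxy)methylidene]-4,4-dimethyl-3-vinylcyclohexan-1-one | CC(C)(C)[Si](C)(C)OC=C1C(=O)CCC(C)(C)[C@H]1C=C
F4 | step 2 | tert-butyldimethylsilyl ketene acetal of 7 | O=C1CCC(C)(C)[C@@H](C=C)[C@]1(C=O)[C@H]2C=C(O[Si](C)(C)C(C)(C)C)O[C@@H]2O[C@H]3C[C@@H](C)CC[C@@H]3C(C)C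
F5 | step 1 | (3S,Z)-2-(hydroxymethylidene)-4,4-dimethyl-3-vinylcyclohexan-1-one | O/C=C1\C(=O)CCC(C)(C)[C@@H]1C=C
F6 | step 1 | diastereomer of 7 formed from F5 (ring-A centres inverted, lactone part as in 7) | O=C1CCC(C)(C)[C@H](C=C)[C@@]1(C=O)[C@H]2CC(=O)O[C@@H]2O[C@H]3C[C@@H](C)CC[C@@H]3C(C)C
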